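**Assumption:** the oxolane is numbered O1, C2 (4-hydroxyphenyl), C3 (aroyl), C4 (4-hydroxybenzyl), C5 (2,4-dihydroxyphenyl), so the given SMILES is the (2S,3S,4S,5R) isomer; spiro compounds are drawn with the ring carbonyl anti to the C2' aryl, and the other spiro epimer would converge in step 6.

**Retrosynthetic overview**
1. Target ⇐ reductive scission (SmI2) of the C3–O(aryl) bond of a spiro[benzofuranone–oxolane] pentaphenol, which frees the 2-hydroxyaroyl group; C3 then settles trans to both neighbours.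
2. Spiro pentaphenol ⇐ hydrogenation of a 4'-arylidene spirocycle from the face opposite the two cis aryl groups (sets C4), with loss of all five benzyl groups.
3. Arylidene spirocycle ⇐ one flask, two ring closures: o-hydroxyaryl ynone → aurone (benzofuranone ring, first), then oxa-Michael/carbopalladation/arylation with an (R)-1-arylpropargyl alcohol and an aryl iodide (oxolane ring, second).
4. Ynone ⇐ salicylaldehyde + arylacetylene (addition, oxidation); alkynol ⇐ catalytic asymmetric alkynylation of 2,4-bis(benzyloxy)benzaldehyde.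

**Route**

Step 1
Reactants: 1 2,4-bis(benzyloxy)benzaldehyde; 2 ethynyltrimethylsilane
Product: 4 (R)-1-[2,4-bis(benzyloxy)phenyl]prop-2-yn-1-ol, via silyl alkynol 3 (not isolated)
Conditions: 2 (3 equiv), Me2Zn (3 equiv), ProPhenol ligand (10 mol %, the antipode that gives the R carbinol), Ph3P=O (20 mol %), toluene, 0 °C; aq NH4Cl; then K2CO3 (0.2 equiv), MeOH, rt
Reagents that add atoms: none
Why: Catalytic asymmetric alkynylation of an aldehyde, in which the chiral dinuclear zinc–ProPhenol alkoxide delivers the alkynylzinc to one face of the formyl group and so sets the carbinol centre that becomes C5 of the target, followed by basic methanolysis of the C–Si bond.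

Step 2
Reactants: 5 4-(benzyloxy)-2-hydroxybenzaldehyde; 6 1-(benzyloxy)-4-ethynylbenzene
Product: 7 1-[4-(benzyloxy)-2-hydroxyphenyl]-3-[4-(benzyloxy)phenyl]prop-2-yn-1-ol (racemic)
Conditions: 6 (2.3 equiv), n-BuLi (2.2 equiv), THF, −78 °C; then 5 (1 equiv), −78 to 0 °C; aq NH4Cl
Reagents that add atoms: none
Why: Lithium acetylide addition to an aldehyde, in which the first equivalent of acetylide only deprotonates the phenol and the second adds to the formyl group, and the new carbinol centre is left racemic because step 3 oxidises it away.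

Step 3
Reactants: 7 1-[4-(benzyloxy)-2-hydroxyphenyl]-3-[4-(benzyloxy)phenyl]prop-2-yn-1-ol
Product: 8 1-[4-(benzyloxy)-2-hydroxyphenyl]-3-[4-(benzyloxy)phenyl]prop-2-yn-1-one
Conditions: MnO2 (10 equiv), CH2Cl2, rt
Reagents that add atoms: none
Why: MnO2 oxidation of a benzylic propargylic alcohol is neutral and selective, so the free phenol, the benzyl ethers and the alkyne survive and the ynone does not cyclise prematurely, and no stereocentre is involved.

Step 4
Reactants: 8 1-[4-(benzyloxy)-2-hydroxyphenyl]-3-[4-(benzyloxy)phenyl]prop-2-yn-1-one; 4 (R)-1-[2,4-bis(benzyloxy)phenyl]prop-2-yn-1-ol; 9 1-(benzyloxy)-4-iodobenzene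
Product: 11 (2R,2'R,5'S)-6-(benzyloxy)-5'-[2,4-bis(benzyloxy)phenyl]-2'-[4-(benzyloxy)phenyl]-4'-{(E)-[4-(benzyloxy)phenyl]methylidene}-3H-spiro[1-benzofuran-2,3'-oxolan]-3-one, via aurone 10 (not isolated)
Conditions: 8 (1 equiv), AgOTf (5 mol %), THF, rt, 2 h; then 4 (1.2 equiv) pre-mixed with t-BuOK (1.2 equiv), 9 (1.3 equiv), Pd(OAc)2 (5 mol %), PPh3 (10 mol %), DMSO, rt, 12 h
Reagents that add atoms: none
Why: Proposed new method: monovalent silver activates the ynone for 5-exo-dig attack of the phenol at the alpha carbon (closest known reaction: silver-catalysed cyclisation of o-hydroxyaryl ynones to aurones), and the (Z)-aurone then enters the three-component oxa-Michael/anti-carbopalladation/reductive-elimination cascade known for propargyl alkoxides with alkylidene malonates and aryl halides under zerovalent palladium, with the aromatic benzofuran-3-olate as the carbon nucleophile, so the benzofuranone ring and then the oxolane ring close in one flask; because the oxa-Michael step is reversible, the untouched (R) carbinol centre of 4 selects the cyclisation transition state with both aryl groups pseudo-equatorial (2',5'-cis), and the spiro centre that also forms is erased in step 6.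

Step 5
Reactants: 11 (2R,2'R,5'S)-6-(benzyloxy)-5'-[2,4-bis(benzyloxy)phenyl]-2'-[4-(benzyloxy)phenyl]-4'-{(E)-[4-(benzyloxy)phenyl]methylidene}-3H-spiro[1-benzofuran-2,3'-oxolan]-3-one
Product: 12 (2R,2'R,4'R,5'R)-5'-(2,4-dihydroxyphenyl)-6-hydroxy-2'-(4-hydroxyphenyl)-4'-[(4-hydroxyphenyl)methyl]-3H-spiro[1-benzofuran-2,3'-oxolan]-3-one
Conditions: H2 (1 atm), Pd/C (10 wt %), EtOAc/MeOH (1:1), rt
Reagents that add atoms: none
Why: Heterogeneous hydrogenation with hydrogenolysis of the five benzyl ethers, in which the two cis aryl groups at C2' and C5' shield one face of the exocyclic alkene so that hydrogen reaches C4' from the other face and the new benzyl group ends up cis to the C5' aryl, while the still quaternary spiro centre rules out enolisation next to the ketone.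

Step 6
Reactants: 12 (2R,2'R,4'R,5'R)-5'-(2,4-dihydroxyphenyl)-6-hydroxy-2'-(4-hydroxyphenyl)-4'-[(4-hydroxyphenyl)methyl]-3H-spiro[1-benzofuran-2,3'-oxolan]-3-one
Product: 14 (2,4-dihydroxyphenyl)[(2S,3S,4S,5R)-5-(2,4-dihydroxyphenyl)-2-(4-hydroxyphenyl)-4-[(4-hydroxyphenyl)methyl]oxolan-3-yl]methanone, via C3-epimeric ketone 13 (not isolated)
Conditions: SmI2 (3 equiv), THF/MeOH (10:1), −78 °C, 30 min; then Et3N (0.5 equiv), MeOH, rt
Reagents that add atoms: none
Why: SmI2 reduction of an alpha-aryloxy ketone, in which the ketyl formed by divalent samarium expels the aryloxide from the spiro carbon to give a samarium enolate and the free ortho-phenol, protonation from the open face gives the all-cis ketone 13, and amine-mediated enolisation then moves the aroyl group trans to both neighbours, which is the thermodynamic arrangement and the C3 configuration of the target.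

**Compound list**
1 | 2,4-bis(benzyloxy)benzaldehyde | O=Cc1ccc(OCc2ccccc2)cc1OCc1ccccc1 | starting material
2 | ethynyltrimethylsilane | C#C[Si](C)(C)C | starting material
3 | (S)-1-[2,4-bis(benzyloxy)phenyl]-3-(trimethylsilyl)prop-2-yn-1-ol (same spatial arrangement as 4; the descriptor changes because silicon raises the alkyne priority) | C[Si](C)(C)C#C[C@H](c1ccc(OCc2ccccc2)cc1OCc1ccccc1)O | intermediate
4 | (R)-1-[2,4-bis(benzyloxy)phenyl]prop-2-yn-1-ol | C#C[C@H](c1ccc(OCc2ccccc2)cc1OCc1ccccc1)O | intermediate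
5 | 4-(benzyloxy)-2-hydroxybenzaldehyde | O=Cc1ccc(OCc2ccccc2)cc1O | starting material
6 | 1-(benzyloxy)-4-ethynylbenzene | C#Cc1ccc(OCc2ccccc2)cc1 | starting material
7 | 1-[4-(benzyloxy)-2-hydroxyphenyl]-3-[4-(benzyloxy)phenyl]prop-2-yn-1-ol (racemic) | OC(C#Cc1ccc(OCc2ccccc2)cc1)c1ccc(OCc2ccccc2)cc1O | intermediate
8 | 1-[4-(benzyloxy)-2-hydroxyphenyl]-3-[4-(benzyloxy)phenyl]prop-2-yn-1-one | O=C(C#Cc1ccc(OCc2ccccc2)cc1)c1ccc(OCc2ccccc2)cc1O | intermediate
9 | 1-(benzyloxy)-4-iodobenzene | Ic1ccc(OCc2ccccc2)cc1 | starting material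
10 | (2Z)-6-(benzyloxy)-2-{[4-(benzyloxy)phenyl]methylidene}-1-benzofuran-3(2H)-one | O=C1c2ccc(OCc3ccccc3)cc2O/C1=C\c1ccc(OCc2ccccc2)cc1 | intermediate
11 | (2R,2'R,5'S)-6-(benzyloxy)-5'-[2,4-bis(benzyloxy)phenyl]-2'-[4-(benzyloxy)phenyl]-4'-{(E)-[4-(benzyloxy)phenyl]methylidene}-3H-spiro[1-benzofuran-2,3'-oxolan]-3-one (2',5'-aryl groups cis) | O=C1c2ccc(OCc4ccccc4)cc2O[C@@]13/C(=C/c2ccc(OCc4ccccc4)cc2)[C@H](c2ccc(OCc4ccccc4)cc2OCc2ccccc2)O[C@@H]3c1ccc(OCc2ccccc2)cc1 | intermediate
12 | (2R,2'R,4'R,5'R)-5'-(2,4-dihydroxyphenyl)-6-hydroxy-2'-(4-hydroxyphenyl)-4'-[(4-hydroxyphenyl)methyl]-3H-spiro[1-benzofuran-2,3'-oxolan]-3-one (2'-aryl, 4'-benzyl and 5'-aryl all cis) | O=C1c2ccc(O)cc2O[C@@]13[C@H](Cc2ccc(O)cc2)[C@H](c2ccc(O)cc2O)O[C@@H]3c1ccc(O)cc1 | intermediate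
13 | (2,4-dihydroxyphenyl)[(2S,3R,4S,5R)-5-(2,4-dihydroxyphenyl)-2-(4-hydroxyphenyl)-4-[(4-hydroxyphenyl)methyl]oxolan-3-yl]methanone (all-cis C3 epimer) | O=C(c1ccc(O)cc1O)[C@@H]1[C@H](Cc2ccc(O)cc2)[C@H](c2ccc(O)cc2O)O[C@@H]1c1ccc(O)cc1 | intermediate
14 | (2,4-dihydroxyphenyl)[(2S,3S,4S,5R)-5-(2,4-dihydroxyphenyl)-2-(4-hydroxyphenyl)-4-[(4-hydroxyphenyl)methyl]oxolan-3-yl]methanone | O=C(c1ccc(O)cc1O)[C@H]1[C@H](Cc2ccc(O)cc2)[C@H](c2ccc(O)cc2O)O[C@@H]1c1ccc(O)cc1 | target

**Total step count:** 6. **Longest linear sequence:** 5 steps (5 + 6 → 7 → 8 → 11 → 12 → 14).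

**Three steps most likely to fail, with fallbacks**

Step 4 (double ring closure). The silver-to-palladium one-flask sequence may stall, or 4 may couple directly with 9. The fallback sets out from 8: the silver-catalysed cyclisation is stopped at aurone 10, which is isolated. In parallel, 1 and 6 are joined by the Me2Zn/ProPhenol alkynylation of step 1 to give the pre-arylated alkynol (R)-1-[2,4-bis(benzyloxy)phenyl]-3-[4-(benzyloxy)phenyl]prop-2-yn-1-ol F1. Then 10 and F1 are united without palladium or an aryl halide by an oxa-Michael/Conia-ene cycloisomerisation (t-BuOK 20 mol %, CuI 10 mol %, THF, rt), which gives the (Z)-arylidene isomer of 11 F2. Hydrogenation of F2 under the conditions of step 5 removes the alkene geometry and returns to the route at 12.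

Step 5 (hydrogenation). Pd/C may open a benzylic C–O bond of the oxolane or give a poor facial ratio. The fallback sets out from 11 and separates the two events. Hydrogen-atom-transfer reduction of the alkene alone (Mn(dpm)3 10 mol %, PhSiH3, t-BuOOH, i-PrOH, rt) is a radical process with no hydrogenolysis, and hydrogen still reaches C4' from the open face; it gives the saturated pentabenzyl spiro ketone F3. Transfer hydrogenolysis (Pd(OH)2/C, cyclohexa-1,4-diene, EtOH, rt) then removes the benzyl groups and returns to the route at 12.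

Step 6 (C–O scission on the pentaphenol). SmI2 may be quenched by the free phenols or over-reduce the liberated ketone. The fallback changes the order of events and sets out from 11. The alkene is reduced as above to the saturated pentabenzyl spiro ketone F3. The C–O bond is then cut with SmI2 (THF/MeOH, −78 °C) while every other phenol is still a benzyl ether, and Et3N/MeOH equilibration gives the pentabenzyl ether of the target, [4-(benzyloxy)-2-hydroxyphenyl][(2S,3S,4S,5R)-5-[2,4-bis(benzyloxy)phenyl]-2-[4-(benzyloxy)phenyl]-4-{[4-(benzyloxy)phenyl]methyl}oxolan-3-yl]methanone F4. A final debenzylation (H2, Pd/C, EtOAc, rt) returns to the route at 14.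

**Further compounds**
F1 | step 4 | (R)-1-[2,4-bis(benzyloxy)phenyl]-3-[4-(benzyloxy)phenyl]prop-2-yn-1-ol | O[C@H](C#Cc1ccc(OCc2ccccc2)cc1)c1ccc(OCc2ccccc2)cc1OCc1ccccc1
F2 | step 4 | (2R,2'R,5'S)-6-(benzyloxy)-5'-[2,4-bis(benzyloxy)phenyl]-2'-[4-(benzyloxy)phenyl]-4'-{(Z)-[4-(benzyloxy)phenyl]methylidene}-3H-spiro[1-benzofuran-2,3'-oxolan]-3-one | O=C1c2ccc(OCc4ccccc4)cc2O[C@@]13/C(=C\c2ccc(OCc4ccccc4)cc2)[C@H](c2ccc(OCc4ccccc4)cc2OCc2ccccc2)O[C@@H]3c1ccc(OCc2ccccc2)cc1
F3 | step 5 | (2R,2'R,4'R,5'R)-6-(benzyloxy)-5'-[2,4-bis(benzyloxy)phenyl]-2'-[4-(benzyloxy)phenyl]-4'-{[4-(benzyloxy)phenyl]methyl}-3H-spiro[1-benzofuran-2,3'-oxolan]-3-one | O=C1c2ccc(OCc4ccccc4)cc2O[C@@]13[C@H](Cc2ccc(OCc4ccccc4)cc2)[C@H](c2ccc(OCc4ccccc4)cc2OCc2ccccc2)O[C@@H]3c1ccc(OCc2ccccc2)cc1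
F4 | step 6 | [4-(benzyloxy)-2-hydroxyphenyl][(2S,3S,4S,5R)-5-[2,4-bis(benzyloxy)phenyl]-2-[4-(benzyloxy)phenyl]-4-{[4-(benzyloxy)phenyl]methyl}oxolan-3-yl]methanone | O=C(c1ccc(OCc2ccccc2)cc1O)[C@H]1[C@H](Cc2ccc(OCc3ccccc3)cc2)[C@H](c2ccc(OCc3ccccc3)cc2OCc2ccccc2)O[C@@H]1c1ccc(OCc2ccccc2)cc1
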